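**Plan** (daucane numbering: C1 quaternary methyl carbon, C2/C3 ring CH2, C4 isopropyl carbinol, C5 ring-fusion CH, C6 ester carbinol, C7=C8(Me), C9 free carbinol, C10 CH2)
- Cuts, in order: phenol acetate; C9–O back to C9–B; then C10–C1 and C8–C9 together, which removes C9–C10 as vinylboronate and opens the seven-membered ring to a cyclopentane with a tertiary boron on C1 and a (Z)-iodoalkene at C8; then the aryl ester C–O, C4–isopropyl, and C5–C6 (aldol) together with C1–B (conjugate boration).
- Forward: the five-membered ring is 3-methylcyclopent-2-enone; boration/aldol, isopropyl addition and esterification dress it; the seven-membered ring closes in step 7.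
- Enabling feature: C10 is a methylene between quaternary C1 and carbinol C9, and C9 carries the sp2 carbon C8 of the ring alkene. The array tertiary alkyl–CH2–CH(O)–alkenyl is what alkyl/alkenyl addition across a vinylboronate builds, and the C1 radical can reach its own alkene only by 4-exo or 5-endo closure.
- Stereochemistry: a chiral copper catalyst sets the boron-bearing C1; this is relayed to C5 and C6 (anti aldol, trans to boron), to C4 (addition anti to the C5 chain), back to C1 (radical addition anti to the C5 chain, trans fusion) and to C9 (pseudo-equatorial boron, oxidised with retention).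

Key step: step 7

Remark: the QuinoxP* antipode used is the one that gives the 3R tertiary boronate; its sense is assumed. Bpin = 4,4,5,5-tetramethyl-1,3,2-dioxaborolan-2-yl.

**Step 1**
Reactants: 1 but-2-yn-1-ol
Product: 3 (Z)-3-iodobut-2-en-1-ol, via cyclic vinylalanate 2 (not isolated)
Conditions: NaAlH2(OCH2CH2OMe)2, THF, 0 °C to rt; then I2, −78 to 0 °C
Reagents that add atoms: iodine, II
Why: Hydroxyl-directed trans-hydroalumination of the alkynol puts aluminium on the distal alkyne carbon in a five-membered alanate, and iodinolysis with retention gives the (Z)-iodoalkene.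

**Step 2**
Reactants: 3 (Z)-3-iodobut-2-en-1-ol
Product: 4 (Z)-3-iodobut-2-enal
Conditions: MnO2, CH2Cl2, rt
Reagents that add atoms: none
Why: MnO2 oxidation of an allylic alcohol is mild enough to keep the Z geometry and the C–I bond.

**Step 3**
Reactants: 5 3-methylcyclopent-2-en-1-one; 4 (Z)-3-iodobut-2-enal
Product: 7 (2S,3R)-2-[(1R,2Z)-1-hydroxy-3-iodobut-2-en-1-yl]-3-methyl-3-(Bpin)cyclopentan-1-one, via boron enolate 6 (not isolated)
Conditions: CuPF6(MeCN)4 (5 mol%), QuinoxP* (6 mol%), LiOtBu (8 mol%), B2pin2 (1.0 equiv), DMSO/THF, rt; then 4, 0 °C; aq NH4Cl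
Reagents that add atoms: bis(pinacolato)diboron, CC1(C)OB(OC1(C)C)B1OC(C)(C)C(C)(C)O1
Why: Copper-catalysed enantioselective conjugate boration sets the boron-bearing quaternary C1 under ligand control and leaves a regiodefined boron enolate, whose closed Zimmerman–Traxler aldol with 4 on the face anti to the Bpin group should give the anti aldol and so C5 and C6.

**Step 4**
Reactants: 7 aldol adduct
Product: 8 (1R,2S,3R)-2-[(1R,2Z)-1-hydroxy-3-iodobut-2-en-1-yl]-3-methyl-1-(propan-2-yl)-3-(Bpin)cyclopentan-1-ol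
Conditions: iPrMgCl, CeCl3 (pre-stirred), THF, −78 °C; aq NH4Cl
Reagents that add atoms: isopropylmagnesium chloride, CC(C)[Mg]Cl
Why: Organocerium 1,2-addition tolerates the enolisable β-hydroxy ketone and should deliver isopropyl to the ketone face anti to the adjacent C5 side chain, so that the new hydroxyl is cis to that chain.

**Step 5**
Reactants: 8 diol; 9 4-acetoxy-3-methoxybenzoic acid
Product: 11 (1R,2Z)-1-[(1S,2R,5R)-2-hydroxy-5-methyl-2-(propan-2-yl)-5-(Bpin)cyclopentyl]-3-iodobut-2-en-1-yl 4-acetoxy-3-methoxybenzoate, via acid chloride 10 (not isolated)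
Conditions: 9, (COCl)2, cat. DMF, CH2Cl2, 0 °C; then 8, pyridine, DMAP, 0 °C to rt
Reagents that add atoms: none
Why: DMAP-catalysed acylation by the acid chloride takes the secondary allylic alcohol and leaves the hindered tertiary alcohol and all stereocentres untouched.

**Step 6**
Reactants: 11 pinacol boronate ester
Product: 12 potassium {(1R,2S,3R)-2-[(1R,2Z)-1-(4-acetoxy-3-methoxybenzoyloxy)-3-iodobut-2-en-1-yl]-3-hydroxy-1-methyl-3-(propan-2-yl)cyclopentyl}trifluoroborate
Conditions: KHF2 (aq), MeOH, rt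
Reagents that add atoms: potassium hydrogen difluoride, [K+].F[H-]F
Why: Fluoride exchange of a pinacol boronate with KHF2 gives the trifluoroborate salt, which turns the tertiary boron into a photo-oxidisable radical precursor.

**Step 7**
Reactants: 12 trifluoroborate; 13 vinylboronic acid pinacol ester
Product: 14 (3R,3aS,4S,7S,8aR)-3-hydroxy-6,8a-dimethyl-3-(propan-2-yl)-7-(Bpin)-1,2,3,3a,4,7,8,8a-octahydroazulen-4-yl 4-acetoxy-3-methoxybenzoate
Conditions: [Ir{dF(CF3)ppy}2(bpy)]PF6 (2 mol%), NiCl2·glyme (10 mol%), 4,4′-di-tert-butyl-2,2′-bipyridine (10 mol%), 13 (5 equiv), DMA, blue LEDs, rt, 0.01 M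
Reagents that add atoms: none
Why: Proposed new method: the excited iridium photocatalyst oxidises the trifluoroborate to the tertiary C1 radical, which has only 4-exo and 5-endo paths to its own iodoalkene and therefore adds to the CH2 end of the vinylboronate (C10–C1); the resulting α-boryl C9 radical is taken up by nickel, and oxidative addition of the tethered (Z)-alkenyl iodide followed by C(sp3)–C(sp2) reductive elimination forms C8–C9. The closest known reaction type is the intermolecular nickel/photoredox three-component alkyl–arylation of vinylboronates with tertiary alkyltrifluoroborates and aryl halides; here two of the three partners sit in one molecule. The seven-membered ring closes in the reductive elimination from an eight-membered nickelacycle, a metal-templated closure and not a radical 7-endo one, and the Z iodide supplies the cis ring alkene. C1 should be set by addition to the radical face anti to the adjacent C5 side chain, which gives the trans ring fusion with the methyl cis to C6. C9 should be set by a product-like chair in which the bulky boryl group is pseudo-equatorial and avoids a syn-axial clash with the C1 methyl, which places boron cis to the C6 ester oxygen. The step needs the radical to add to the vinylboronate before it meets nickel and the ring closure to beat intermolecular coupling; the known reluctance of nickel to couple tertiary radicals, the excess of 13 and high dilution of 12 should secure both.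

**Step 8**
Reactants: 14 allylic boronate
Product: 15 (3R,3aS,4S,7S,8aR)-3,7-dihydroxy-6,8a-dimethyl-3-(propan-2-yl)-1,2,3,3a,4,7,8,8a-octahydroazulen-4-yl 4-acetoxy-3-methoxybenzoate
Conditions: 30% H2O2, pH 7 phosphate buffer, THF, 0 °C
Reagents that add atoms: hydrogen peroxide, OO
Why: Peroxide oxidation of the allylic boronic ester proceeds by 1,2-migration of C9 from boron to oxygen with retention and without allylic transposition, and the neutral buffer should spare both esters.

**Step 9**
Reactants: 15 aryl acetate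
Product: 16 (3R,3aS,4S,7S,8aR)-3,7-dihydroxy-6,8a-dimethyl-3-(propan-2-yl)-1,2,3,3a,4,7,8,8a-octahydroazulen-4-yl 4-hydroxy-3-methoxybenzoate
Conditions: K2CO3 (0.2 equiv), MeOH, 0 °C
Reagents that add atoms: none
Why: Base-catalysed methanolysis (transesterification) cleaves the phenyl acetate much faster than the hindered secondary aroyl ester, whose carbonyl is further deactivated once the phenoxide forms.

**Compound list**
1 | but-2-yn-1-ol | CC#CCO | starting material
2 | cyclic sodium alkenyl(alkoxy)bis(2-methoxyethoxy)aluminate (five-membered O–Al–C3=C2–C1 ring) | CC1=CCO[Al-]1(OCCOC)OCCOC.[Na+] | intermediate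
3 | (Z)-3-iodobut-2-en-1-ol | C/C(I)=C/CO | intermediate
4 | (Z)-3-iodobut-2-enal | C/C(I)=C/C=O | intermediate
5 | 3-methylcyclopent-2-en-1-one | CC1=CC(=O)CC1 | starting material
6 | (R)-4,4,5,5-tetramethyl-2-{[3-methyl-3-(Bpin)cyclopent-1-en-1-yl]oxy}-1,3,2-dioxaborolane | C[C@@]1(CCC(OB2OC(C)(C)C(C)(C)O2)=C1)B1OC(C)(C)C(C)(C)O1 | intermediate
7 | (2S,3R)-2-[(1R,2Z)-1-hydroxy-3-iodobut-2-en-1-yl]-3-methyl-3-(Bpin)cyclopentan-1-one | O[C@@H](/C=C(/C)I)[C@H]1C(=O)CC[C@]1(C)B2OC(C)(C)C(C)(C)O2 | intermediate
8 | (1R,2S,3R)-2-[(1R,2Z)-1-hydroxy-3-iodobut-2-en-1-yl]-3-methyl-1-(propan-2-yl)-3-(Bpin)cyclopentan-1-ol | O[C@@H](/C=C(/C)I)[C@H]1[C@](O)(C(C)C)CC[C@]1(C)B2OC(C)(C)C(C)(C)O2 | intermediate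
9 | 4-acetoxy-3-methoxybenzoic acid | CC(=O)Oc1ccc(cc1OC)C(O)=O | starting material
10 | 4-acetoxy-3-methoxybenzoyl chloride | CC(=O)Oc1ccc(cc1OC)C(Cl)=O | intermediate
11 | (1R,2Z)-1-[(1S,2R,5R)-2-hydroxy-5-methyl-2-(propan-2-yl)-5-(Bpin)cyclopentyl]-3-iodobut-2-en-1-yl 4-acetoxy-3-methoxybenzoate | COc1cc(C(=O)O[C@@H](/C=C(/C)I)[C@H]2[C@](O)(C(C)C)CC[C@]2(C)B3OC(C)(C)C(C)(C)O3)ccc1OC(C)=O | intermediate
12 | potassium {(1R,2S,3R)-2-[(1R,2Z)-1-(4-acetoxy-3-methoxybenzoyloxy)-3-iodobut-2-en-1-yl]-3-hydroxy-1-methyl-3-(propan-2-yl)cyclopentyl}trifluoroborate | COc1cc(C(=O)O[C@@H](/C=C(/C)I)[C@H]2[C@](O)(C(C)C)CC[C@]2(C)[B-](F)(F)F)ccc1OC(C)=O.[K+] | intermediate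
13 | vinylboronic acid pinacol ester (2-ethenyl-4,4,5,5-tetramethyl-1,3,2-dioxaborolane) | C=CB1OC(C)(C)C(C)(C)O1 | starting material
14 | (3R,3aS,4S,7S,8aR)-3-hydroxy-6,8a-dimethyl-3-(propan-2-yl)-7-(Bpin)-1,2,3,3a,4,7,8,8a-octahydroazulen-4-yl 4-acetoxy-3-methoxybenzoate (trans-fused) | COc1cc(C(=O)O[C@H]2C=C(C)[C@@H](B4OC(C)(C)C(C)(C)O4)C[C@@]3(C)CC[C@@](O)(C(C)C)[C@H]23)ccc1OC(C)=O | intermediate
15 | (3R,3aS,4S,7S,8aR)-3,7-dihydroxy-6,8a-dimethyl-3-(propan-2-yl)-1,2,3,3a,4,7,8,8a-octahydroazulen-4-yl 4-acetoxy-3-methoxybenzoate | COc1cc(C(=O)O[C@H]2C=C(C)[C@@H](O)C[C@@]3(C)CC[C@@](O)(C(C)C)[C@H]23)ccc1OC(C)=O | intermediate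
16 | (3R,3aS,4S,7S,8aR)-3,7-dihydroxy-6,8a-dimethyl-3-(propan-2-yl)-1,2,3,3a,4,7,8,8a-octahydroazulen-4-yl 4-hydroxy-3-methoxybenzoate | COc1cc(C(=O)O[C@H]2C=C(C)[C@@H](O)C[C@@]3(C)CC[C@@](O)(C(C)C)[C@H]23)ccc1O | target

**Total steps:** 9. **Longest linear sequence:** 9 (1 to 16; 7 steps from 5).

**Steps most likely to fail**

1. Step 7 (Proposed new method). The tertiary radical may be captured by nickel before it adds to the vinylboronate (direct C1–C8 coupling), the nickel coupling may run between molecules instead of closing the ring, or the face selectivity at C9 may be poor. Fallback, from 12 back to 15, with known reactions only: 12 is irradiated with the iridium photocatalyst and 13 in wet DMA without nickel, a photoredox Giese-type hydroalkylation, to give the 2-(Bpin)ethyl compound F1. Buffered H2O2 gives the primary alcohol F2, and Dess–Martin periodinane gives the aldehyde F3. An intramolecular Nozaki–Hiyama–Kishi reaction (CrCl2, cat. NiCl2, DMSO) of the (Z)-alkenyl iodide onto the aldehyde then forms C8–C9 and the seven-membered ring and returns 15.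

2. Step 3. The boryl-copper species may attack the β-iodoenal (conjugate boration or displacement of iodide) instead of leaving it for the aldol, and the aldol may not discriminate well between the methyl and Bpin faces. Fallback, from 1 and 5 back to 8: 1 is oxidised with MnO2 to but-2-ynal F4. The boration/aldol of 5 is run with F4 to give the alkynyl aldol F5, and iPrMgCl/CeCl3 gives the alkynyl diol F6. Ruthenium-catalysed trans-hydrosilylation ([Cp*Ru(MeCN)3]PF6, Et3SiH) places silicon on the distal alkyne carbon to give the (Z)-vinylsilane F7, and iododesilylation with N-iodosuccinimide in hexafluoroisopropanol returns 8.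

3. Step 4. The isopropyl reagent may reduce the hindered ketone by β-hydride transfer, enolise it or trigger retro-aldol cleavage, or add to boron. Fallback, from 7 back to 8: isopropenylmagnesium bromide with CeCl3, an sp2 nucleophile without a β-hydride, gives the isopropenyl carbinol F8. Diimide (2-nitrobenzenesulfonylhydrazide, Et3N) then saturates only the 1,1-disubstituted alkene and returns 8.

**Further compounds**
F1 | step 7 | analogue of 12 with CH2CH2Bpin on C1 in place of BF3K, on the face anti to the C5 side chain | COc1cc(C(=O)O[C@@H](/C=C(/C)I)[C@H]2[C@](O)(C(C)C)CC[C@]2(C)CCB3OC(C)(C)C(C)(C)O3)ccc1OC(C)=O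
F2 | step 7 | 2-hydroxyethyl analogue of F1 | COc1cc(C(=O)O[C@@H](/C=C(/C)I)[C@H]2[C@](O)(C(C)C)CC[C@]2(C)CCO)ccc1OC(C)=O
F3 | step 7 | 2-oxoethyl (aldehyde) analogue of F1 | COc1cc(C(=O)O[C@@H](/C=C(/C)I)[C@H]2[C@](O)(C(C)C)CC[C@]2(C)CC=O)ccc1OC(C)=O
F4 | step 3 | but-2-ynal | CC#CC=O
F5 | step 3 | (2S,3R)-2-[(1R)-1-hydroxybut-2-yn-1-yl]-3-methyl-3-(Bpin)cyclopentan-1-one | O[C@@H](C#CC)[C@H]1C(=O)CC[C@]1(C)B2OC(C)(C)C(C)(C)O2
F6 | step 3 | (1R,2S,3R)-2-[(1R)-1-hydroxybut-2-yn-1-yl]-3-methyl-1-(propan-2-yl)-3-(Bpin)cyclopentan-1-ol | O[C@@H](C#CC)[C@H]1[C@](O)(C(C)C)CC[C@]1(C)B2OC(C)(C)C(C)(C)O2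
F7 | step 3 | (1R,2S,3R)-2-[(1R,2Z)-1-hydroxy-3-(triethylsilyl)but-2-en-1-yl]-3-methyl-1-(propan-2-yl)-3-(Bpin)cyclopentan-1-ol | O[C@@H](/C=C(/C)[Si](CC)(CC)CC)[C@H]1[C@](O)(C(C)C)CC[C@]1(C)B2OC(C)(C)C(C)(C)O2
F8 | step 4 | (1S,2S,3R)-2-[(1R,2Z)-1-hydroxy-3-iodobut-2-en-1-yl]-3-methyl-1-(prop-1-en-2-yl)-3-(Bpin)cyclopentan-1-ol | O[C@@H](/C=C(/C)I)[C@H]1[C@](O)(C(C)=C)CC[C@]1(C)B2OC(C)(C)C(C)(C)O2
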